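## Retrosynthetic overview

1. Side chain last: Heck coupling of an exocyclic (E)-vinyl iodide (made from a vinylsilane) with 2-methylbut-3-en-2-ol.
2. Cycloheptane ring, closed last (key step): C4a–C5 bond by decarboxylative 7-endo radical addition of a primary alkyl radical to the β-carbon of a 3-(1-hydroxycyclohexyl)-5-alkylidene-5,6-dihydropyran-2-one; this sets C4a and C9a and completes the bicyclo[4.3.1]decane.
3. Dihydropyranone ring, third: iodide-triggered aldol of the cyclohexanone with methyl propiolate (sets C9), copper-mediated coupling with a cis-silylstannylated propargyl alcohol, then lactonisation.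
4. Saturated δ-lactone, second and temporary: radical opening of an epoxide by Cp2TiCl and addition to methyl acrylate makes the C7 quaternary centre trans to the C12 oxygen; the lactone masks C12–OH and stores the later radical precursor as a carboxyl group.
5. Cyclohexane ring, first: bought as 3-methylcyclohex-2-en-1-one; deconjugative acetalisation and Shi epoxidation give the absolute configuration.

Assumption: locants C1–C12 follow the 7,9-propanocyclohepta[c]pyran numbering of the target (C1 lactone C=O, C3 OCH2, C4 alkylidene carbon, C4a/C9a ring fusion, C7 methyl-bearing bridgehead, C8 one-carbon bridge, C9 hydroxylated bridgehead, C10–C12 three-carbon bridge, C12 carbinol).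

## Route

Step 1
Reactants: 1 3-methylcyclohex-2-en-1-one
Product: 2 7-methyl-1,4-dioxaspiro[4.5]dec-7-ene
Conditions: HOCH2CH2OH (1.5 equiv), PPTS (5 mol%), benzene, reflux, Dean–Stark; minor conjugated isomer removed by distillation
Reagents that add atoms: ethane-1,2-diol (OCCO)
Why: Deconjugative acetalisation: the intermediate dienol ether is protonated kinetically at the α-carbon, which moves the alkene to C7=C8 of the spiro acetal, where the quaternary centre and the carbinol are needed, and masks the future C9 ketone; no stereocentre is formed.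

Step 2
Reactants: 2 7-methyl-1,4-dioxaspiro[4.5]dec-7-ene
Product: 3 (1'R,6'S)-1'-methylspiro[1,3-dioxolane-2,3'-[7]oxabicyclo[4.1.0]heptane]
Conditions: L-fructose-derived Shi ketone (enantiomer of the usual catalyst, 30 mol%), KHSO5 (as 2KHSO5·KHSO4·K2SO4, 1.4 equiv), K2CO3, Bu4NHSO4 (cat.), MeCN/CH2(OMe)2/aq. Na2B4O7 buffer, 0 °C
Reagents that add atoms: potassium peroxymonosulfate ([K+].[O-]S(=O)(=O)OO)
Why: Shi asymmetric epoxidation (chiral dioxirane, spiro transition state) of the trisubstituted alkene sets the absolute configuration of the future C12 carbinol; the D-fructose ketone gives the (R,R)-oxide of 1-phenylcyclohexene, so its enantiomer is used here, and the ee can be raised by recrystallising 7.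

Step 3
Reactants: 3 (1'R,6'S)-1'-methylspiro[1,3-dioxolane-2,3'-[7]oxabicyclo[4.1.0]heptane]; 4 methyl acrylate
Product: 7 (4aS,8aS)-4a-methylhexahydro-2H-chromene-2,6(3H)-dione, via hydroxy ester acetal 5 (not isolated), via lactone acetal 6 (not isolated)
Conditions: Cp2TiCl2 (20 mol%), Zn (2 equiv), 2,4,6-collidine·HCl (2.5 equiv), methyl acrylate (4 equiv), THF, rt; then 1 M aq. HCl/THF, 40 °C, concentrate from toluene
Reagents that add atoms: water (O)
Why: Nugent–RajanBabu/Gansäuer reductive epoxide opening by Cp2TiCl (trivalent titanium, formed in the flask) gives the tertiary β-titanoxy radical, which adds to the acrylate (Giese addition) anti to the bulky titanoxy group and so creates the C7 quaternary centre trans to the C12 oxygen; aqueous acid then frees the ketone and closes the trans-fused δ-lactone.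

Step 4
Reactants: 8 prop-2-yn-1-ol
Product: 9 (2Z)-2-(tributylstannyl)-3-(trimethylsilyl)prop-2-en-1-ol
Conditions: Me3SiSnBu3 (1.05 equiv), Pd(PPh3)4 (2 mol%), THF, 65 °C
Reagents that add atoms: trimethyl(tributylstannyl)silane (C[Si](C)(C)[Sn](CCCC)(CCCC)CCCC)
Why: Palladium-catalysed silylstannation of a terminal alkyne is a cis addition that puts tin on the internal carbon and silicon on the terminal carbon, so the geometry of the later exocyclic alkene is fixed here.

Step 5
Reactants: 7 (4aS,8aS)-4a-methylhexahydro-2H-chromene-2,6(3H)-dione; 10 methyl prop-2-ynoate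
Product: 11 methyl (2Z)-2-[(4aS,6R,8aS)-6-hydroxy-4a-methyl-2-oxooctahydro-2H-chromen-6-yl]-3-iodoprop-2-enoate
Conditions: Et2AlI (1.5 equiv), methyl prop-2-ynoate (1.5 equiv), CH2Cl2, 0 °C to rt; aq. KNaC4H4O6 work-up
Reagents that add atoms: diethylaluminium iodide (CC[Al](I)CC)
Why: Iodide-triggered halo-aldol (β-iodo Morita–Baylis–Hillman) reaction: iodide adds to the aluminium-activated propiolate and the allenolate attacks the ketone equatorially, away from the axial angular methyl of the rigid trans-fused bicycle, which sets the C9 carbinol with the new carbon cis to the lactone arm and gives the (Z)-β-iodoacrylate.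

Step 6
Reactants: 11 methyl (2Z)-2-[(4aS,6R,8aS)-6-hydroxy-4a-methyl-2-oxooctahydro-2H-chromen-6-yl]-3-iodoprop-2-enoate; 9 (2Z)-2-(tributylstannyl)-3-(trimethylsilyl)prop-2-en-1-ol
Product: 13 (4aS,6R,8aS)-6-hydroxy-4a-methyl-6-{(5E)-2-oxo-5-[(trimethylsilyl)methylidene]-5,6-dihydro-2H-pyran-3-yl}octahydro-2H-chromen-2-one, via hydroxy dienoate 12 (not isolated)
Conditions: Cu(O2CC4H3S) (copper thiophene-2-carboxylate, 1.5 equiv), NMP, 0 °C to rt; then PPTS (10 mol%), PhMe, 50 °C
Reagents that add atoms: none
Why: Liebeskind–Allred copper-mediated Stille-type coupling joins the two sp2 carbons with retention of both alkene geometries, and the (Z)-ester then lactonises onto the allylic alcohol to give the 5-alkylidene-5,6-dihydropyran-2-one; no new stereocentre.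

Step 7
Reactants: 13 (4aS,6R,8aS)-6-hydroxy-4a-methyl-6-{(5E)-2-oxo-5-[(trimethylsilyl)methylidene]-5,6-dihydro-2H-pyran-3-yl}octahydro-2H-chromen-2-one
Product: 15 (4E,4aS,7S,9R,9aR,12S)-9,12-dihydroxy-7-methyl-4-[(trimethylsilyl)methylidene]octahydro-1H-7,9-propanocyclohepta[c]pyran-1-one, via cesium carboxylate 14 (not isolated)
Conditions: CsOH·H2O (1.05 equiv), THF/H2O, 0 °C; evaporate; Ru(bpz)3(PF6)2 (2 mol%), DMSO/H2O 20:1, 455 nm LEDs, rt, Ar; pH 5 KH2PO4 work-up
Reagents that add atoms: cesium hydroxide ([Cs+].[OH-])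
Why: Proposed new method: the closest known reactions are the photoredox decarboxylative Giese addition of carboxylates and 7-endo radical cyclisations onto α-substituted acrylates; CsOH opens only the saturated δ-lactone to carboxylate 14 (the conjugated α-branched dihydropyranone is much less electrophilic, and the cesium and hydroxide oxygen leave again with the carboxyl carbon), the excited ruthenium complex (triplet energy near 48 kcal/mol, too low to sensitise the dienyl lactone) oxidises the carboxylate to CO2 and the primary C5 radical, which can reach only the β-carbon C4a (7-endo; the α-carbon is fully substituted and polarity-mismatched) and is expected to attack the lactone face turned toward the C8 methylene when the lactone carbonyl is hydrogen-bonded to the C9 hydroxyl, which sets C4a, and the α-lactonyl radical is then reduced to the enolate and protonated on the face away from the three-carbon bridge to give the trans ring fusion at C9a, which should also be the thermodynamic one.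

Step 8
Reactants: 15 (4E,4aS,7S,9R,9aR,12S)-9,12-dihydroxy-7-methyl-4-[(trimethylsilyl)methylidene]octahydro-1H-7,9-propanocyclohepta[c]pyran-1-one
Product: 16 (4E,4aS,7S,9R,9aR,12S)-9,12-dihydroxy-4-(iodomethylidene)-7-methyloctahydro-1H-7,9-propanocyclohepta[c]pyran-1-one
Conditions: NIS (1.2 equiv), (CF3)2CHOH, 0 °C, dark
Reagents that add atoms: N-iodosuccinimide (O=C1CCC(=O)N1I)
Why: Electrophilic ipso-iododesilylation of the vinylsilane via a β-silyl cation proceeds with retention in hexafluoroisopropanol, so iodine takes the place of silicon cis to C4a and no stereocentre is touched.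

Step 9
Reactants: 16 (4E,4aS,7S,9R,9aR,12S)-9,12-dihydroxy-4-(iodomethylidene)-7-methyloctahydro-1H-7,9-propanocyclohepta[c]pyran-1-one; 17 2-methylbut-3-en-2-ol
Product: 18 (4E,4aS,7S,9R,9aR,12S)-9,12-dihydroxy-4-[(2E)-4-hydroxy-4-methylpent-2-en-1-ylidene]-7-methyloctahydro-1H-7,9-propanocyclohepta[c]pyran-1-one (CNP0116574.1)
Conditions: Pd(OAc)2 (10 mol%), Bu4NCl (1 equiv), NaHCO3 (2.5 equiv), 2-methylbut-3-en-2-ol (3 equiv), DMF, 40 °C
Reagents that add atoms: none
Why: Jeffery-type Mizoroki–Heck reaction: the alkenylpalladium iodide adds to the terminal alkene carbon and β-hydride elimination, possible only toward the new diene because the carbinol carbon bears no hydrogen, gives the (E)-alkene with the vinyl iodide geometry retained.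

## Compound list

1 | 3-methylcyclohex-2-en-1-one | CC1=CC(=O)CCC1 | starting material
2 | 7-methyl-1,4-dioxaspiro[4.5]dec-7-ene | CC1=CCCC2(C1)OCCO2 | intermediate
3 | (1'R,6'S)-1'-methylspiro[1,3-dioxolane-2,3'-[7]oxabicyclo[4.1.0]heptane] | C[C@@]12CC3(OCCO3)CC[C@@H]1O2 | intermediate
4 | methyl acrylate (methyl prop-2-enoate) | C=CC(=O)OC | starting material
5 | methyl 3-[(7S,8S)-8-hydroxy-7-methyl-1,4-dioxaspiro[4.5]decan-7-yl]propanoate | COC(=O)CC[C@@]1(C)CC2(OCCO2)CC[C@@H]1O | intermediate
6 | (4a'S,8a'S)-4a'-methylhexahydrospiro[1,3-dioxolane-2,6'-chromen]-2'(3'H)-one | O=C1CC[C@@]2(C)CC3(OCCO3)CC[C@@H]2O1 | intermediate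
7 | (4aS,8aS)-4a-methylhexahydro-2H-chromene-2,6(3H)-dione (trans-fused keto δ-lactone) | O=C1CC[C@@]2(C)CC(=O)CC[C@@H]2O1 | intermediate
8 | prop-2-yn-1-ol | C#CCO | starting material
9 | (2Z)-2-(tributylstannyl)-3-(trimethylsilyl)prop-2-en-1-ol | OC/C(=C/[Si](C)(C)C)[Sn](CCCC)(CCCC)CCCC | intermediate
10 | methyl prop-2-ynoate | C#CC(=O)OC | starting material
11 | methyl (2Z)-2-[(4aS,6R,8aS)-6-hydroxy-4a-methyl-2-oxooctahydro-2H-chromen-6-yl]-3-iodoprop-2-enoate | O=C1CC[C@@]2(C)C[C@@](O)(/C(=C/I)C(=O)OC)CC[C@@H]2O1 | intermediate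
12 | methyl (2Z,4E)-2-[(4aS,6R,8aS)-6-hydroxy-4a-methyl-2-oxooctahydro-2H-chromen-6-yl]-4-(hydroxymethyl)-5-(trimethylsilyl)penta-2,4-dienoate | O=C1CC[C@@]2(C)C[C@@](O)(/C(C(=O)OC)=C/C(CO)=C\[Si](C)(C)C)CC[C@@H]2O1 | intermediate
13 | (4aS,6R,8aS)-6-hydroxy-4a-methyl-6-{(5E)-2-oxo-5-[(trimethylsilyl)methylidene]-5,6-dihydro-2H-pyran-3-yl}octahydro-2H-chromen-2-one | O=C1CC[C@@]2(C)C[C@@](O)(C3=C/C(=C\[Si](C)(C)C)COC3=O)CC[C@@H]2O1 | intermediate
14 | cesium 3-[(1S,2S,5R)-2,5-dihydroxy-1-methyl-5-{(5E)-2-oxo-5-[(trimethylsilyl)methylidene]-5,6-dihydro-2H-pyran-3-yl}cyclohexyl]propanoate | [Cs+].[O-]C(=O)CC[C@@]1(C)C[C@@](O)(C2=C/C(=C\[Si](C)(C)C)COC2=O)CC[C@@H]1O | intermediate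
15 | (4E,4aS,7S,9R,9aR,12S)-9,12-dihydroxy-7-methyl-4-[(trimethylsilyl)methylidene]octahydro-1H-7,9-propanocyclohepta[c]pyran-1-one | C[Si](C)(C)/C=C1/COC(=O)[C@@H]2[C@@H]1CC[C@@]1(C)C[C@]2(O)CC[C@@H]1O | intermediate
16 | (4E,4aS,7S,9R,9aR,12S)-9,12-dihydroxy-4-(iodomethylidene)-7-methyloctahydro-1H-7,9-propanocyclohepta[c]pyran-1-one | I/C=C1/COC(=O)[C@@H]2[C@@H]1CC[C@@]1(C)C[C@]2(O)CC[C@@H]1O | intermediate
17 | 2-methylbut-3-en-2-ol | C=CC(C)(C)O | starting material
18 | (4E,4aS,7S,9R,9aR,12S)-9,12-dihydroxy-4-[(2E)-4-hydroxy-4-methylpent-2-en-1-ylidene]-7-methyloctahydro-1H-7,9-propanocyclohepta[c]pyran-1-one | CC(C)(O)/C=C/C=C1/COC(=O)[C@@H]2[C@@H]1CC[C@@]1(C)C[C@]2(O)CC[C@@H]1O | target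

## Step count and risks

Total steps: 9. Longest linear sequence: 8 steps (steps 1, 2, 3, 5, 6, 7, 8, 9; step 4 is a one-step side branch).

First risk, step 7 (key radical cyclisation): the primary radical must reach, from a diaxial chair, a β-carbon that is internal to the dienoate. A 1,5-hydrogen shift, attack at the α-carbon, the wrong face at C4a, or residual photoisomerisation of the silyl alkene may compete. The fallback inverts the order of the two bonds made at C4a; it sets out from 11 and comes back at 15. CsOH opens the saturated lactone of 11 to cesium 3-[(1S,2S,5R)-2,5-dihydroxy-5-[(1Z)-2-iodo-1-(methoxycarbonyl)ethenyl]-1-methylcyclohexyl]propanoate F1. The same photoredox decarboxylation then lets the primary radical add 7-endo to the small, strongly activated β-iodoacrylate carbon, and the adduct radical expels an iodine atom (radical addition–elimination). This gives methyl (1R,6S,7S)-1,7-dihydroxy-6-methylbicyclo[4.3.1]dec-2-ene-2-carboxylate F2. The alkenyl group of stannane 9 is then added to C3 of F2 from the exo face, away from the three-carbon bridge, by rhodium-catalysed conjugate addition ([Rh(cod)(MeCN)2]BF4, THF/H2O, 60 °C). This gives methyl (1R,2R,3S,6S,7S)-1,7-dihydroxy-3-[(1E)-3-hydroxy-1-(trimethylsilyl)prop-1-en-2-yl]-6-methylbicyclo[4.3.1]decane-2-carboxylate F3, which PPTS in warm toluene lactonises to 15.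

Second risk, step 5 (halo-aldol on a ketone): ketones are much poorer acceptors than aldehydes in iodide-triggered aldol reactions, retro-aldol is easy, and 7 is neopentyl-like. The fallback makes the metallated dienoate first; it sets out from 9 (with 10 and 7) and comes back at 12, which the lactonisation of step 6 turns into 13. I2 in CH2Cl2 converts 9 with retention into (2Z)-2-iodo-3-(trimethylsilyl)prop-2-en-1-ol F4. Sonogashira coupling of F4 with 10 (PdCl2(PPh3)2, CuI, K2CO3, THF) gives methyl (4E)-4-(hydroxymethyl)-5-(trimethylsilyl)pent-4-en-2-ynoate F5. Syn-hydroalumination of F5 with i-Bu2AlH/N-methylmorpholine N-oxide (one extra equivalent for the hydroxyl) puts aluminium on C2, and this alkenylalane adds to ketone 7 to give 12 directly. This fallback also bypasses the hindered coupling of step 6.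

Third risk, step 3 (titanium-mediated radical addition): the tertiary β-titanoxy radical may lose a β-hydrogen to a second titanium centre faster than it adds to methyl acrylate, the acrylate can oligomerise, and the trans selectivity may be moderate. The fallback generates the same radical by hydrogen-atom transfer; it sets out from 3 and comes back at 5, which the acid treatment of step 3 converts into 7. Et2Al(tmp) (diethylaluminium 2,2,6,6-tetramethylpiperidide) in benzene isomerises epoxide 3 to (8S)-7-methylidene-1,4-dioxaspiro[4.5]decan-8-ol F6. Fe(acac)3/PhSiH3 in EtOH with 4 (Baran reductive olefin coupling) then delivers a hydrogen atom to the methylene carbon, and the tertiary radical adds to the acrylate anti to the neighbouring hydroxyl to give 5.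

## Further compounds

F1 | step 7 | cesium 3-[(1S,2S,5R)-2,5-dihydroxy-5-[(1Z)-2-iodo-1-(methoxycarbonyl)ethenyl]-1-methylcyclohexyl]propanoate | [Cs+].[O-]C(=O)CC[C@@]1(C)C[C@@](O)(/C(=C/I)C(=O)OC)CC[C@@H]1O
F2 | step 7 | methyl (1R,6S,7S)-1,7-dihydroxy-6-methylbicyclo[4.3.1]dec-2-ene-2-carboxylate | COC(=O)C1=CCC[C@@]2(C)C[C@]1(O)CC[C@@H]2O
F3 | step 7 | methyl (1R,2R,3S,6S,7S)-1,7-dihydroxy-3-[(1E)-3-hydroxy-1-(trimethylsilyl)prop-1-en-2-yl]-6-methylbicyclo[4.3.1]decane-2-carboxylate | COC(=O)[C@@H]1[C@@H](/C(CO)=C\[Si](C)(C)C)CC[C@@]2(C)C[C@]1(O)CC[C@@H]2O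
F4 | step 5 | (2Z)-2-iodo-3-(trimethylsilyl)prop-2-en-1-ol | OC/C(I)=C/[Si](C)(C)C
F5 | step 5 | methyl (4E)-4-(hydroxymethyl)-5-(trimethylsilyl)pent-4-en-2-ynoate | OC/C(C#CC(=O)OC)=C/[Si](C)(C)C
F6 | step 3 | (8S)-7-methylidene-1,4-dioxaspiro[4.5]decan-8-ol | C=C1CC2(CC[C@@H]1O)OCCO2
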